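Numbering follows the daucane skeleton: C1 is the methyl-bearing ring-fusion carbon, C2 and C3 the cyclopentane methylenes, C4 the isopropyl carbinol, C5 the ring-fusion CH, C6 the ester carbinol, C7 a methylene, C8 the carbon carrying the exocyclic C14 methylene, C9 the secondary carbinol and C10 the methylene returning to C1. The target 23 is the (1R,4R,5S,6S,9S) isomer.

## The problem

Compound 23 is a trans-fused hydroazulene: a cyclopentane (ring A) and a cycloheptane (ring B) share the C1–C5 bond, and the two ring-B bonds that leave ring A (C1–C10 and C5–C6) lie on opposite faces. Four of the five stereocentres (C1, C4, C5, C6) form one contiguous cluster, and C9 sits alone on the far side of ring B. C1 is quaternary and cannot be corrected later, so it has to be set first and by a catalyst. From there C1 can steer the adjacent C5, C5 can steer C4 (attack on a C4 ketone anti to the C5 substituent), and the C4 hydroxyl together with C5 can steer C6 by chelation. The weak link in this relay is that the two carbon substituents on C1, the methyl group and the CH2 arm that becomes C10, differ little in size. C9 has no neighbour to lean on and can only be controlled in the ring closure. The vanillate ester and its free phenol will not survive hydride, strong base or organolithium or Grignard reagents. The tertiary C4 alcohol is β to C6 and invites dehydration or retro-aldol cleavage whenever C6 is a carbonyl. The allylic alcohol with its 1,1-disubstituted alkene rules out hydrogenation and strong acid late in the route. The enabling feature is the C9 carbinol next to the C8=C14 methylene in ring B: a 2-substituted allylic alcohol, which is the direct product of adding a C8 vinyl metal to a C9 aldehyde.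

## Retrosynthesis

**23 from 22.** Only the O–Si bond of the phenol is cut. The phenol is masked as its tert-butyldimethylsilyl ether 22 because a free phenol would interfere with the esterification and the organometallic ring closure. An aryl silyl ether can be removed at the end with buffered fluoride without touching the ester or the allylic alcohol.

**22 from 21 (key disconnection).** The C8–C9 bond is cut, which opens ring B to the monocyclic bromoalkene aldehyde 21. A cut at C7–C8 or C9–C10 would ask for an sp3–sp3 ring closure with no functional handle. A cut at C6–C7 would leave both C8 and C9 to be functionalised on a medium ring. A metathesis closure could not deliver the exocyclic methylene and the alcohol together. Compound 21 already holds four of the five stereocentres and the ester. The forward reaction must turn the vinyl bromide into a nucleophile that ignores the ester and the free tertiary alcohol, close a seven-membered ring, and set C9.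

**21 from 19.** The aldehyde carbon C9 is traced back to the terminal alkene of an allyl group, through diol 20. An allyl group is inert to every organometallic used before this point and is unmasked in one operation. A protected hydroxyethyl arm would need two steps and a protecting group orthogonal to the phenol silyl ether. The forward reaction must cleave the monosubstituted alkene and spare the 2-bromoalkene.

**19 from 14 and 17.** The acyl–oxygen bond at C6 is cut, giving diol 14 and the silyl-protected vanillic acid 17, which comes from vanillic acid 15 through the bis-silyl derivative 16. Esterification is placed here because 14 differentiates itself: only the secondary C6 alcohol can be acylated. After ring closure the C9 alcohol would compete.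

**14 from 13 and 12.** The C6–C7 bond is cut, giving the β-hydroxy aldehyde 13 and 2,3-dibromopropene 12. Adding carbon to a C6 aldehyde is preferred to reducing a C6 ketone. In the chelate between the aldehyde oxygen and the C4 hydroxyl, the exposed face lies next to H5, and a nucleophile entering there gives the required (S)-C6. A hydride entering the corresponding ketone from the same face would give the epimer. Aldehyde 13 is not stored; it is released from its dimethyl acetal 11 in the same flask.

**11 from 9 and 10.** The C4–isopropyl bond is cut, leading to ketone 9 and isopropylmagnesium chloride 10. Addition to a 2-substituted cyclopentanone anti to the substituent places the new hydroxyl cis to the C6 carbon, as required. The alternative of coupling an enol triflate with the isopropyl group would leave the cis oxygen–carbon pair to be installed separately on a hindered alkene.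

**9 from 7 and 8.** The C5–C6 bond is cut. C6 is introduced at the aldehyde oxidation level, as the acetal carbon of trimethyl orthoformate 8, onto the silyl enol ether 7. The position next to the quaternary carbon can only be reached through the enolate that the conjugate addition produces, so that enolate is kept as 7. The forward reaction has to place C6 anti to the allyl group on C1.

**7 from 4 and 5.** The C1–methyl bond is cut: catalytic asymmetric conjugate addition of trimethylaluminium 5 to enone 4, with the aluminium enolate 6 silylated in the flask. Methyl is added to an allyl-bearing enone, not the reverse, because methyl transfer from 5 to β-substituted cyclopentenones is the best-established way to make such a quaternary centre, whereas an allyl group cannot be delivered in a 1,4 sense with comparable control.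

**4 from 1 and 2.** Enone 4 comes from 3-ethoxycyclopent-2-en-1-one 1 and allylmagnesium bromide 2 by 1,2-addition (adduct 3) and acid-induced transposition.

## Roads not taken

**Alternative 1:** Buchner ring expansion. The cut removes C1–C5 and C1–C10 together. In the forward direction a rhodium carbenoid at C1, generated with Rh2(OAc)4 from an α-methyl diazoketone, adds to the ipso–ortho bond of a 4-methoxyphenyl group, and the norcaradiene opens to the dihydroazulenone A1. Its merit is speed: both rings and the quaternary carbon arise in one step from an arene, with the C4 carbinol already in place. For this target the weak points are what A1 carries and what it lacks. It has a ketone at C2 that must be deleted and an enol ether at C8 where a methylene is needed. It has no oxygen at C6 or C9. Its three ring double bonds must be told apart to install the trans ring fusion, the 6α oxygen and the 9α alcohol. A carbenoid flanked by a methyl group is also prone to 1,2-hydride shift, and the 1,3-induction from C4 to C1 is not assured. Alternative 1 is clearly better in the number of carbon–carbon bond-forming steps. The chosen plan sets against this that 22 leaves the key step with every oxidation level and stereocentre final, so no redox work is done on the medium ring.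

**Alternative 2:** Nitrile oxide cycloaddition as a masked tertiary aldol. The cut removes C5–C6 and O–C4. In the forward direction a 2-bromoallyl-substituted nitrile oxide adds across the C4=C5 bond of a 1-isopropylcyclopentene to give isoxazoline A2. Its merit is real: the concerted addition fixes the cis relation of the C4 oxygen and the C5–C6 bond in a single event, which the chosen plan obtains only through two substrate-controlled steps. A2 would also feed the same chromium-mediated closure, so this road differs in how the cyclisation substrate is built, not in how ring B is closed. Its weak points are three. The dipolarophile is a trisubstituted alkene flanked by a quaternary carbon, so furoxan formation would compete. Facial selectivity rests on the same methyl-versus-CH2 discrimination as in the chosen plan, but at a higher temperature. After N–O cleavage C6 is a ketone, and the chelate model that favours the correct epimer for carbon addition to a C6 aldehyde predicts the wrong epimer for hydride addition to a C6 ketone. The chosen plan reaches the cyclisation substrate in fewer steps and sets C6 by the addition that the model supports.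

**Alternative 3:** Claisen ring expansion of a 2-methylenetetrahydrofuran. The cut forms C1–C10 while C6–O breaks: a thermal [3,3] shift of an allyl vinyl ether embedded in the cyclic enol ether gives the cycloheptenone A3. Its merits are considerable. Ring B and the quaternary C1 arise together, and C1 is set by suprafacial transfer from a C6–O stereocentre, not by a methyl-versus-CH2 preference. The C5=C6 alkene of A3 is also well placed for hydroboration from the α face, which would give the 5α-H/6α-OH pair in one step. In these respects it is better than the chosen plan. Its weak points lie before and after the key step. The rearrangement substrate needs a tetrasubstituted C1=C5 alkene carrying a tertiary allylic silyl ether, which may ionise under the heating needed to form a quaternary centre. After the rearrangement the C9 ketone must be methylenated selectively at C8 and then reduced, with the same uncertainty at C9. The vanillate must then be introduced while the C9 alcohol is present, which costs protecting-group steps. The chosen plan sets against this that C8, C14 and the C9 alcohol appear in one step and that the ester is carried through the ring closure.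

Key step: step 9

Assumption: in reactions at C5 the allyl group on C1 is treated as effectively larger than the methyl group, and the antipode of the carbene ligand that delivers methyl to give (R)-7 is used.

## Route

Step 1
Reactants: 1 3-ethoxycyclopent-2-en-1-one; 2 allylmagnesium bromide
Product: 4 3-(prop-2-en-1-yl)cyclopent-2-en-1-one, via bromomagnesium alkoxide 3 (not isolated)
Conditions: THF, 0 °C; then 1 M HCl, 0 °C, short contact
Reagents that add atoms: none
Why: Stork–Danheiser alkylative enone transposition: 1,2-addition to the vinylogous ester, then acid hydrolysis of the enol ether with loss of water gives the 3-substituted enone; cold, brief acid treatment should keep the skipped diene from moving into conjugation.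

Step 2
Reactants: 4 3-(prop-2-en-1-yl)cyclopent-2-en-1-one; 5 trimethylaluminium
Product: 7 triethyl{[(3R)-3-methyl-3-(prop-2-en-1-yl)cyclopent-1-en-1-yl]oxy}silane, via dimethylaluminium enolate 6 (not isolated)
Conditions: Cu(OTf)2 (5 mol %), chiral sulfonate-bearing N-heterocyclic carbene ligand (5 mol %), THF, −78 °C; then Et3SiOTf, −78 to 0 °C
Reagents that add atoms: triethylsilyl trifluoromethanesulfonate, CC[Si](CC)(CC)OS(=O)(=O)C(F)(F)F
Why: Copper-catalysed asymmetric conjugate addition of a trialkylaluminium to a β-substituted cyclopentenone creates the quaternary C1, its configuration fixed by the ligand antipode; in-flask O-silylation preserves the C4=C5 enolate regiochemistry, which could not be regenerated from the ketone.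

Step 3
Reactants: 7 triethyl{[(3R)-3-methyl-3-(prop-2-en-1-yl)cyclopent-1-en-1-yl]oxy}silane; 8 trimethyl orthoformate
Product: 9 (2S,3R)-2-(dimethoxymethyl)-3-methyl-3-(prop-2-en-1-yl)cyclopentan-1-one
Conditions: TMSOTf (10 mol %), CH2Cl2, −78 °C; Et3N quench
Reagents that add atoms: none
Why: Mukaiyama-type alkylation of a silyl enol ether by the dimethoxycarbenium ion formed from the orthoformate places C6 on C5 at the aldehyde oxidation level; attack anti to the allyl group on the adjacent C1 puts the acetal cis to the methyl group, and the low temperature is relied on to amplify the small size difference.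

Step 4
Reactants: 9 (2S,3R)-2-(dimethoxymethyl)-3-methyl-3-(prop-2-en-1-yl)cyclopentan-1-one; 10 isopropylmagnesium chloride
Product: 11 (1R,2R,3R)-2-(dimethoxymethyl)-3-methyl-1-(propan-2-yl)-3-(prop-2-en-1-yl)cyclopentan-1-ol
Conditions: CeCl3 (anhydrous), THF, −78 to 0 °C; aq. NH4Cl
Reagents that add atoms: none
Why: Organocerium 1,2-addition suppresses enolisation and β-hydride reduction of the hindered ketone; the isopropyl group enters C4 anti to the C5 acetal substituent, so the new hydroxyl ends cis to C6.

Step 5
Reactants: 11 (1R,2R,3R)-2-(dimethoxymethyl)-3-methyl-1-(propan-2-yl)-3-(prop-2-en-1-yl)cyclopentan-1-ol; 12 2,3-dibromoprop-1-ene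
Product: 14 (1R,2S,3R)-2-[(1S)-3-bromo-1-hydroxybut-3-en-1-yl]-3-methyl-1-(propan-2-yl)-3-(prop-2-en-1-yl)cyclopentan-1-ol, via hydroxy aldehyde 13 (not isolated)
Conditions: 1 M HCl, THF, 0 °C to rt; then NaHCO3 to pH 6, In powder, THF/H2O, rt
Reagents that add atoms: water, O
Why: Acetal hydrolysis followed by an indium-mediated Barbier 2-bromoallylation in water; the aldehyde oxygen and the cis C4 hydroxyl chelate the metal in a six-membered ring fused to the cyclopentane, and the allyl reagent attacks the convex face next to H5, away from C1 and its methyl group (Cram-chelate control), which gives (S)-C6. The C5 centre of 13 is not at risk, because the formyl group is already in its more stable position between the hydroxyl and methyl groups.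

Step 6
Reactants: 15 4-hydroxy-3-methoxybenzoic acid
Product: 17 4-[(tert-butyldimethylsilyl)oxy]-3-methoxybenzoic acid, via bis-silyl derivative 16 (not isolated)
Conditions: TBSCl (2.2 equiv), imidazole, DMF, rt; then AcOH/THF/H2O, rt
Reagents that add atoms: tert-butyldimethylsilyl chloride, CC(C)(C)[Si](C)(C)Cl
Why: Exhaustive silylation followed by selective hydrolysis of the labile silyl ester; the aryl silyl ether is stable to dilute acid.

Step 7
Reactants: 14 (1R,2S,3R)-2-[(1S)-3-bromo-1-hydroxybut-3-en-1-yl]-3-methyl-1-(propan-2-yl)-3-(prop-2-en-1-yl)cyclopentan-1-ol; 17 4-[(tert-butyldimethylsilyl)oxy]-3-methoxybenzoic acid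
Product: 19 (1S)-3-bromo-1-[(1S,2R,5R)-2-hydroxy-5-methyl-2-(propan-2-yl)-5-(prop-2-en-1-yl)cyclopentyl]but-3-en-1-yl 4-[(tert-butyldimethylsilyl)oxy]-3-methoxybenzoate, via mixed anhydride 18 (not isolated)
Conditions: 17, 2,4,6-Cl3C6H2COCl, Et3N, THF, rt; then 14, DMAP, toluene, 60 °C
Reagents that add atoms: none
Why: Yamaguchi esterification: the acylpyridinium formed from the mixed anhydride is reactive enough for the hindered secondary C6 alcohol, while the tertiary C4 alcohol is not acylated; no stereocentre is touched.

Step 8
Reactants: 19 (1S)-3-bromo-1-[(1S,2R,5R)-2-hydroxy-5-methyl-2-(propan-2-yl)-5-(prop-2-en-1-yl)cyclopentyl]but-3-en-1-yl 4-[(tert-butyldimethylsilyl)oxy]-3-methoxybenzoate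
Product: 21 (1S)-3-bromo-1-[(1S,2R,5R)-2-hydroxy-5-methyl-5-(2-oxoethyl)-2-(propan-2-yl)cyclopentyl]but-3-en-1-yl 4-[(tert-butyldimethylsilyl)oxy]-3-methoxybenzoate, via vicinal diol 20 (not isolated)
Conditions: OsO4 (2 mol %), NaIO4 (4 equiv), 2,6-lutidine, dioxane/H2O, rt
Reagents that add atoms: osmium tetroxide, O=[Os](=O)(=O)=O; sodium periodate, [Na+].[O-][I](=O)(=O)=O
Why: Lemieux–Johnson oxidative cleavage: the electron-rich monosubstituted alkene is dihydroxylated much faster than the bromine-deactivated 2-bromoalkene, and periodate cleaves the diol to the C9 aldehyde. The C4 hydroxyl cannot form a lactol with C9 because the two groups sit on opposite faces of ring A.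

Step 9
Reactants: 21 (1S)-3-bromo-1-[(1S,2R,5R)-2-hydroxy-5-methyl-5-(2-oxoethyl)-2-(propan-2-yl)cyclopentyl]but-3-en-1-yl 4-[(tert-butyldimethylsilyl)oxy]-3-methoxybenzoate
Product: 22 (3R,3aS,4S,7S,8aR)-3,7-dihydroxy-8a-methyl-6-methylidene-3-(propan-2-yl)decahydroazulen-4-yl 4-[(tert-butyldimethylsilyl)oxy]-3-methoxybenzoate
Conditions: CrCl2 (6 equiv), NiCl2 (2 mol %), DMSO/THF, rt, 0.005 M
Reagents that add atoms: none
Why: Divalent chromium reduces NiCl2 to zerovalent nickel, which inserts into the C8–Br bond; the vinylnickel transmetalates to trivalent chromium, and the vinylchromium adds to the C9 aldehyde while nickel returns to the cycle (Nozaki–Hiyama–Kishi reaction). The closest known reaction type is the intramolecular coupling of 2-bromoalkenes with aldehydes to give 2-methylenecycloalkanols, which is established for medium rings and tolerates esters, silyl ethers and free hydroxyl groups. Ring B closes by a 7-exo-trig attack of C8 on the carbonyl carbon, the oxygen staying outside the ring. The new stereocentre C9 is controlled by the substrate: the two tethers leave ring A trans, so the forming trans-fused cycloheptane adopts a chair-like arrangement in which the chromium-bound oxygen lies pseudo-equatorial, away from the axial C1 methyl that is 1,3 to C9, and this leads to the 9α (S) alcohol. The step needs chemoselectivity for the aldehyde over the aryl ester and the tertiary hydroxyl, which the low basicity and aldehyde preference of organochromium reagents secure. It needs cyclisation over oligomerisation, which high dilution and the placement of both arms on adjacent ring carbons secure. The 2-methylene allylic alcohol appears directly, so no later redox step or olefination is needed on the seven-membered ring.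

Step 10
Reactants: 22 (3R,3aS,4S,7S,8aR)-3,7-dihydroxy-8a-methyl-6-methylidene-3-(propan-2-yl)decahydroazulen-4-yl 4-[(tert-butyldimethylsilyl)oxy]-3-methoxybenzoate
Product: 23 (3R,3aS,4S,7S,8aR)-3,7-dihydroxy-8a-methyl-6-methylidene-3-(propan-2-yl)decahydroazulen-4-yl 4-hydroxy-3-methoxybenzoate
Conditions: TBAF, AcOH, THF, 0 °C
Reagents that add atoms: none
Why: Fluoride cleaves the aryl silyl ether; buffering with acetic acid keeps the phenoxide from attacking the ester, and the allylic and tertiary alcohols are untouched.

## Compound list

1 | 3-ethoxycyclopent-2-en-1-one | CCOC1=CC(=O)CC1 | starting material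
2 | allylmagnesium bromide | C=CC[Mg]Br | starting material
3 | bromomagnesium 3-ethoxy-1-(prop-2-en-1-yl)cyclopent-2-en-1-olate (racemic) | CCOC1=CC(CC=C)(O[Mg]Br)CC1 | intermediate (not isolated)
4 | 3-(prop-2-en-1-yl)cyclopent-2-en-1-one | C=CCC1=CC(=O)CC1 | intermediate
5 | trimethylaluminium | C[Al](C)C | starting material
6 | dimethylaluminium (3R)-3-methyl-3-(prop-2-en-1-yl)cyclopent-1-en-1-olate | C[Al](C)OC1=C[C@](C)(CC1)CC=C | intermediate (not isolated)
7 | triethyl{[(3R)-3-methyl-3-(prop-2-en-1-yl)cyclopent-1-en-1-yl]oxy}silane | CC[Si](CC)(CC)OC1=C[C@](C)(CC1)CC=C | intermediate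
8 | trimethyl orthoformate | COC(OC)OC | starting material
9 | (2S,3R)-2-(dimethoxymethyl)-3-methyl-3-(prop-2-en-1-yl)cyclopentan-1-one | COC(OC)[C@@H]1[C@](C)(CCC1=O)CC=C | intermediate
10 | isopropylmagnesium chloride | CC(C)[Mg]Cl | starting material
11 | (1R,2R,3R)-2-(dimethoxymethyl)-3-methyl-1-(propan-2-yl)-3-(prop-2-en-1-yl)cyclopentan-1-ol | COC(OC)[C@@H]1[C@](C)(CC[C@@]1(O)C(C)C)CC=C | intermediate
12 | 2,3-dibromoprop-1-ene | C=C(Br)CBr | starting material
13 | (1R,2R,5R)-2-hydroxy-5-methyl-2-(propan-2-yl)-5-(prop-2-en-1-yl)cyclopentane-1-carbaldehyde | O=C[C@@H]1[C@](C)(CC[C@@]1(O)C(C)C)CC=C | intermediate (not isolated)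
14 | (1R,2S,3R)-2-[(1S)-3-bromo-1-hydroxybut-3-en-1-yl]-3-methyl-1-(propan-2-yl)-3-(prop-2-en-1-yl)cyclopentan-1-ol | C=C(Br)C[C@H](O)[C@@H]1[C@](C)(CC[C@@]1(O)C(C)C)CC=C | intermediate
15 | 4-hydroxy-3-methoxybenzoic acid (vanillic acid) | COc1cc(C(=O)O)ccc1O | starting material
16 | tert-butyldimethylsilyl 4-[(tert-butyldimethylsilyl)oxy]-3-methoxybenzoate | COc1cc(C(=O)O[Si](C)(C)C(C)(C)C)ccc1O[Si](C)(C)C(C)(C)C | intermediate (not isolated)
17 | 4-[(tert-butyldimethylsilyl)oxy]-3-methoxybenzoic acid | COc1cc(C(=O)O)ccc1O[Si](C)(C)C(C)(C)C | intermediate
18 | 4-[(tert-butyldimethylsilyl)oxy]-3-methoxybenzoic 2,4,6-trichlorobenzoic anhydride | COc1cc(C(=O)OC(=O)c2c(Cl)cc(Cl)cc2Cl)ccc1O[Si](C)(C)C(C)(C)C | intermediate (not isolated)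
19 | (1S)-3-bromo-1-[(1S,2R,5R)-2-hydroxy-5-methyl-2-(propan-2-yl)-5-(prop-2-en-1-yl)cyclopentyl]but-3-en-1-yl 4-[(tert-butyldimethylsilyl)oxy]-3-methoxybenzoate | C=C(Br)C[C@H](OC(=O)c1ccc(O[Si](C)(C)C(C)(C)C)c(OC)c1)[C@@H]1[C@](C)(CC[C@@]1(O)C(C)C)CC=C | intermediate
20 | (1S)-3-bromo-1-[(1S,2R,5R)-5-(2,3-dihydroxypropyl)-2-hydroxy-5-methyl-2-(propan-2-yl)cyclopentyl]but-3-en-1-yl 4-[(tert-butyldimethylsilyl)oxy]-3-methoxybenzoate (both epimers at the new secondary carbinol) | C=C(Br)C[C@H](OC(=O)c1ccc(O[Si](C)(C)C(C)(C)C)c(OC)c1)[C@@H]1[C@](C)(CC[C@@]1(O)C(C)C)CC(O)CO | intermediate (not isolated)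
21 | (1S)-3-bromo-1-[(1S,2R,5R)-2-hydroxy-5-methyl-5-(2-oxoethyl)-2-(propan-2-yl)cyclopentyl]but-3-en-1-yl 4-[(tert-butyldimethylsilyl)oxy]-3-methoxybenzoate | C=C(Br)C[C@H](OC(=O)c1ccc(O[Si](C)(C)C(C)(C)C)c(OC)c1)[C@@H]1[C@](C)(CC[C@@]1(O)C(C)C)CC=O | intermediate
22 | (3R,3aS,4S,7S,8aR)-3,7-dihydroxy-8a-methyl-6-methylidene-3-(propan-2-yl)decahydroazulen-4-yl 4-[(tert-butyldimethylsilyl)oxy]-3-methoxybenzoate | C=C1C[C@H](OC(=O)c3ccc(O[Si](C)(C)C(C)(C)C)c(OC)c3)[C@@H]2[C@](C)(CC[C@@]2(O)C(C)C)C[C@@H]1O | intermediate
23 | (3R,3aS,4S,7S,8aR)-3,7-dihydroxy-8a-methyl-6-methylidene-3-(propan-2-yl)decahydroazulen-4-yl 4-hydroxy-3-methoxybenzoate | C=C1C[C@H](OC(=O)c2ccc(O)c(OC)c2)[C@@H]2[C@](C)(CC[C@@]2(O)C(C)C)C[C@@H]1O | target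

## Step count and least certain steps

Total: 10 steps. Longest linear sequence: 9 steps (steps 1 to 5 and 7 to 10, from 1); step 6 is a one-step side branch.

**Step 9 (key step).** Two things may go wrong. The vinylchromium may be protonated or couple between molecules before it reaches the aldehyde, since a seven-membered closure is slow. The facial preference at the aldehyde may also be too weak, so that the C9 epimer accompanies 22. The fallback sets out from the cyclisation mixture of 22 and its epimer and returns to 22. The mixture containing (3R,3aS,4S,7R,8aR)-3,7-dihydroxy-8a-methyl-6-methylidene-3-(propan-2-yl)decahydroazulen-4-yl 4-[(tert-butyldimethylsilyl)oxy]-3-methoxybenzoate F8 would be oxidised at the allylic alcohol with Dess–Martin periodinane to (3R,3aS,4S,8aR)-3-hydroxy-8a-methyl-6-methylidene-7-oxo-3-(propan-2-yl)decahydroazulen-4-yl 4-[(tert-butyldimethylsilyl)oxy]-3-methoxybenzoate F9. This enone would then be reduced under reagent control by a Corey–Bakshi–Shibata reduction (oxazaborolidine antipode chosen to deliver hydride to the β face, catecholborane, −78 °C) to give 22. This replaces substrate control in the ring closure by reagent control on the closed ring.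

**Step 3.** The likely failure is poor facial selectivity at C5, because methyl and allyl differ little in size, together with epimerisation of the α-acyl acetal centre through its enol. The fallback sets out from 7 and returns at 14. It forms the C5–C6 bond with the whole side chain in a closed transition state at low temperature. Compound 7 would be cleaved with MeLi (THF, 0 °C) to lithium (3R)-3-methyl-3-(prop-2-en-1-yl)cyclopent-1-en-1-olate F2, which is transmetalated with Cy2BCl at −78 °C to dicyclohexyl{[(3R)-3-methyl-3-(prop-2-en-1-yl)cyclopent-1-en-1-yl]oxy}borane F3. Addition of freshly prepared 3-bromobut-3-enal F1 (Dess–Martin oxidation of the commercial bromo homoallylic alcohol) should give, through a Zimmerman–Traxler chair of the ring-locked E enolate, the anti aldol (2S,3R)-2-[(1S)-3-bromo-1-hydroxybut-3-en-1-yl]-3-methyl-3-(prop-2-en-1-yl)cyclopentan-1-one F4 after buffered methanolic work-up. Silylation (TMSCl, imidazole) would give (2S,3R)-2-{(1S)-3-bromo-1-[(trimethylsilyl)oxy]but-3-en-1-yl}-3-methyl-3-(prop-2-en-1-yl)cyclopentan-1-one F5, which guards against retro-aldol cleavage. Addition of 10 with CeCl3 would give (1R,2S,3R)-2-{(1S)-3-bromo-1-[(trimethylsilyl)oxy]but-3-en-1-yl}-3-methyl-1-(propan-2-yl)-3-(prop-2-en-1-yl)cyclopentan-1-ol F6, and a citric acid work-up would remove the silyl group to give 14. This path is shorter. It is held in reserve because it depends on a fragile, enolisable aldehyde and a retro-aldol-prone adduct.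

**Step 5.** Chelation may be incomplete in water, so that attack occurs through an open, dipole-controlled arrangement and C6 is formed as a mixture. The tertiary β-hydroxy aldehyde may also lose water under the acid used for hydrolysis. The fallback sets out from 13 and returns at 14. Compound 13 would be isolated after a milder hydrolysis (oxalic acid on wet silica). It would then be treated in CH2Cl2 at −78 °C with a chiral bis-sulfonamide-derived B-(2-bromoallyl)diazaborolidine, so that C6 is set by the reagent (asymmetric allylboration) and not by the substrate. No new substrate-derived compound is formed.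

**Step 4.** The hindered, enolisable ketone may be deprotonated at C5, or reduced by β-hydride transfer from the isopropyl reagent, in place of addition. The fallback sets out from 9 and returns at 11. Isopropenylmagnesium bromide with CeCl3 (an sp2 nucleophile without transferable β-hydrogen) would give (1S,2R,3R)-2-(dimethoxymethyl)-3-methyl-1-(prop-1-en-2-yl)-3-(prop-2-en-1-yl)cyclopentan-1-ol F7. The 1,1-disubstituted alkene of this compound would then be reduced in the presence of the monosubstituted allyl group by a Mukaiyama-type hydrogen-atom-transfer hydrogenation (Mn(dpm)3, PhSiH3, tert-butyl hydroperoxide, isopropanol), which favours the alkene that gives a tertiary radical, to reach 11.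

## Further compounds

F1 | step 3 | 3-bromobut-3-enal | C=C(Br)CC=O
F2 | step 3 | lithium (3R)-3-methyl-3-(prop-2-en-1-yl)cyclopent-1-en-1-olate | [Li]OC1=C[C@](C)(CC1)CC=C
F3 | step 3 | dicyclohexyl{[(3R)-3-methyl-3-(prop-2-en-1-yl)cyclopent-1-en-1-yl]oxy}borane | C=CC[C@]1(C)C=C(OB(C2CCCCC2)C2CCCCC2)CC1
F4 | step 3 | (2S,3R)-2-[(1S)-3-bromo-1-hydroxybut-3-en-1-yl]-3-methyl-3-(prop-2-en-1-yl)cyclopentan-1-one | C=C(Br)C[C@H](O)[C@@H]1[C@](C)(CCC1=O)CC=C
F5 | step 3 | (2S,3R)-2-{(1S)-3-bromo-1-[(trimethylsilyl)oxy]but-3-en-1-yl}-3-methyl-3-(prop-2-en-1-yl)cyclopentan-1-one | C=C(Br)C[C@H](O[Si](C)(C)C)[C@@H]1[C@](C)(CCC1=O)CC=C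
F6 | step 3 | (1R,2S,3R)-2-{(1S)-3-bromo-1-[(trimethylsilyl)oxy]but-3-en-1-yl}-3-methyl-1-(propan-2-yl)-3-(prop-2-en-1-yl)cyclopentan-1-ol | C=C(Br)C[C@H](O[Si](C)(C)C)[C@@H]1[C@](C)(CC[C@@]1(O)C(C)C)CC=C
F7 | step 4 | (1S,2R,3R)-2-(dimethoxymethyl)-3-methyl-1-(prop-1-en-2-yl)-3-(prop-2-en-1-yl)cyclopentan-1-ol | COC(OC)[C@@H]1[C@](C)(CC[C@@]1(O)C(C)=C)CC=C
F0 | step 5 | none | none
F8 | step 9 | (3R,3aS,4S,7R,8aR)-3,7-dihydroxy-8a-methyl-6-methylidene-3-(propan-2-yl)decahydroazulen-4-yl 4-[(tert-butyldimethylsilyl)oxy]-3-methoxybenzoate | C=C1C[C@H](OC(=O)c3ccc(O[Si](C)(C)C(C)(C)C)c(OC)c3)[C@@H]2[C@](C)(CC[C@@]2(O)C(C)C)C[C@H]1O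
F9 | step 9 | (3R,3aS,4S,8aR)-3-hydroxy-8a-methyl-6-methylidene-7-oxo-3-(propan-2-yl)decahydroazulen-4-yl 4-[(tert-butyldimethylsilyl)oxy]-3-methoxybenzoate | C=C1C[C@H](OC(=O)c3ccc(O[Si](C)(C)C(C)(C)C)c(OC)c3)[C@@H]2[C@](C)(CC[C@@]2(O)C(C)C)CC1=O
A1 | alternative 1 | 3-isopropyl-6-methoxy-8a-methyl-3-(triethylsilyloxy)-3,8a-dihydroazulen-1(2H)-one | CC(C)[C@]1(O[Si](CC)(CC)CC)CC(=O)[C@]2(C)C=CC(OC)=CC=C12
A2 | alternative 2 | 3-(2-bromoallyl)-4-[2-(tert-butyldiphenylsilyloxy)ethyl]-6a-isopropyl-4-methyl-4,5,6,6a-tetrahydro-3aH-cyclopenta[d]isoxazole | C=C(Br)CC1=NO[C@@]2(C(C)C)CC[C@](C)(CCO[Si](c3ccccc3)(c3ccccc3)C(C)(C)C)[C@@H]12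
A3 | alternative 3 | 3-isopropyl-8a-methyl-3-(triethylsilyloxy)-2,3,5,6,8,8a-hexahydroazulen-7(1H)-one | O=C1CCC=C2[C@](O[Si](CC)(CC)CC)(C(C)C)CC[C@]2(C)C1
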